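**Retrosynthetic overview**

1. The C8 ester is disconnected last, to the core alcohol and (E)-2-(acetoxymethyl)but-2-enoic acid (from the tert-butyl Morita–Baylis–Hillman adduct of acetaldehyde by acetylation, 1,3-acetate shift and acidolysis).
2. Key disconnection C7–C8: the C8 carbinol is bonded to C7, the β-carbon of the α-methylene γ-lactone (O–C6, C7, C11=C13, C12=O). This is the retron of a 3-(metallomethyl)butenolide adding through its ring carbon to an aldehyde, and it opens the ten-membered carbocycle C1–C10 to a seco bromo aldehyde.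
3. The furanone ring (O, C3=C2, C1=O, C10) comes from a γ-hydroxy ynone by gold-catalysed hydrative cyclisation. The ynone comes from a carbonylative Sonogashira union of an alkynol (C1, C2, C8–C10), CO (C3) and a Z-vinyl iodide (C4–C7, C11–C13).
4. C10 is set by Sharpless epoxidation of (E)-3-methylpent-2-en-4-yn-1-ol. C6 comes from (R)-5-oxotetrahydrofuran-2-carboxylic acid, whose lactone becomes the hydroxymethyl butenolide (selenoxide route) after Z-iodo-olefination.
5. Ring order: butenolide (carried from the chiral-pool lactone), then furanone, then the ten-membered carbocycle, whose closure unveils the α-methylene lactone.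

Key step: step 16

Remark on the chemistry: germacrane numbering is used throughout (C1 furanone ketone, C2=C3, C4(CH3)=C5, C6 lactone OCH, C7, C8 carbinol, C9, C10 quaternary, C11=C13, C12 lactone carbonyl); the C13 bromide and the C8 aldehyde are carried as silyl ethers until the last steps before ring closure, because radical bromination of a C11 methyl group or late cleavage of a C8 alkene would not be selective in this polyene.

**Alkynol (C1, C2, C8–C10)**

Step 1
Reactants: 1 (E)-3-methylpent-2-en-4-yn-1-ol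
Product: 2 [(2S,3S)-3-ethynyl-3-methyloxiran-2-yl]methanol
Conditions: Ti(OiPr)4 (10 mol %), L-(+)-diethyl tartrate (12 mol %), t-BuOOH, 4 Å molecular sieves, CH2Cl2, −20 °C
Reagents that add atoms: tert-butyl hydroperoxide, CC(C)(C)OO
Why: Sharpless asymmetric epoxidation of a primary allylic alcohol; L-(+)-tartrate should give the (2S,3S)-epoxide, in the same sense as with other E-configured 3,3-disubstituted allylic alcohols, which sets the future C10.

Step 2
Reactants: 2 [(2S,3S)-3-ethynyl-3-methyloxiran-2-yl]methanol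
Product: 3 (R)-3-methylpent-4-yne-1,3-diol
Conditions: NaAlH2(OCH2CH2OMe)2, THF, −20 → 0 °C; aq. work-up
Reagents that add atoms: none
Why: Hydroxyl-directed reductive opening of a 2,3-epoxy alcohol: the aluminium alkoxide delivers hydride to C2, the less substituted epoxide carbon, so the 1,3-diol forms and the tertiary C–O bond (future C10–O) is never broken.

Step 3
Reactants: 3 (R)-3-methylpent-4-yne-1,3-diol
Product: 4 (R)-5-[(tert-butyldiphenylsilyl)oxy]-3-methylpent-1-yn-3-ol
Conditions: TBDPSCl, imidazole, CH2Cl2, 0 °C → rt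
Reagents that add atoms: tert-butyl(chloro)diphenylsilane, CC(C)(C)[Si](Cl)(c1ccccc1)c1ccccc1
Why: Selective silylation of the primary over the tertiary alcohol; the bulky silyl ether is chosen so that the C8 oxygen should not add to the gold-activated alkyne in step 12.

**Butenolide vinyl iodide (C4–C7, C11–C13)**

Step 4
Reactants: 5 (R)-5-oxotetrahydrofuran-2-carboxylic acid
Product: 6 (R)-5-(hydroxymethyl)dihydrofuran-2(3H)-one
Conditions: BH3·SMe2, THF, 0 °C → rt; aq. work-up
Reagents that add atoms: none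
Why: Borane reduces the carboxylic acid through its acyloxyborane much faster than the lactone (chemoselective acid reduction), and the stereocentre (future C6) is not touched.

Step 5
Reactants: 6 (R)-5-(hydroxymethyl)dihydrofuran-2(3H)-one
Product: 7 (R)-5-oxotetrahydrofuran-2-carbaldehyde
Conditions: Dess–Martin periodinane, CH2Cl2, 0 °C → rt; used crude
Reagents that add atoms: none
Why: Dess–Martin oxidation works without base, so the α-acyloxy aldehyde should form without epimerisation.

Step 6
Reactants: 7 (R)-5-oxotetrahydrofuran-2-carbaldehyde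
Product: 8 (R)-5-[(Z)-2-iodoprop-1-en-1-yl]dihydrofuran-2(3H)-one
Conditions: EtPPh3I, n-BuLi, THF; I2, −78 °C; NaN(SiMe3)2, −20 °C; then 7, −78 → −20 °C
Reagents that add atoms: ethyltriphenylphosphonium iodide, CC[P+](c1ccccc1)(c1ccccc1)c1ccccc1.[I-]; iodine, II
Why: Wittig olefination with the α-iodo ylide Ph3P=C(I)CH3 (Stork–Zhao variant) is kinetically Z-selective, placing iodine cis to the lactone carbon, which fixes the C4=C5 geometry of the target; fast addition at −78 °C should spare the lactone and the α-stereocentre.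

Step 7
Reactants: 8 (R)-5-[(Z)-2-iodoprop-1-en-1-yl]dihydrofuran-2(3H)-one
Product: 10 (5R)-5-[(Z)-2-iodoprop-1-en-1-yl]-3-(phenylselanyl)dihydrofuran-2(3H)-one (C3 epimers), via lithium enolate 9 (not isolated)
Conditions: LiN(iPr)2, THF, −78 °C; PhSeBr, −78 °C
Reagents that add atoms: phenylselenenyl bromide, Br[Se]c1ccccc1
Why: Kinetic deprotonation at the lactone α-carbon (future C11) and α-selenenylation of the enolate install the handle for the later unsaturation; the new centre is lost in step 9, so its configuration does not matter.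

Step 8
Reactants: 10 (5R)-5-[(Z)-2-iodoprop-1-en-1-yl]-3-(phenylselanyl)dihydrofuran-2(3H)-one
Product: 12 (5R)-3-(hydroxymethyl)-5-[(Z)-2-iodoprop-1-en-1-yl]-3-(phenylselanyl)dihydrofuran-2(3H)-one (C3 epimers), via lithium enolate 11 (not isolated)
Conditions: LiN(iPr)2, THF, −78 °C; CH2O (gas, from cracked paraformaldehyde); then AcOH, −78 °C
Reagents that add atoms: formaldehyde, C=O
Why: The selenium-stabilised lactone enolate adds to monomeric formaldehyde (aldol addition), bringing in C13 at the alcohol oxidation level; the vinyl iodide is inert at −78 °C.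

Step 9
Reactants: 12 (5R)-3-(hydroxymethyl)-5-[(Z)-2-iodoprop-1-en-1-yl]-3-(phenylselanyl)dihydrofuran-2(3H)-one
Product: 14 (R)-3-(hydroxymethyl)-5-[(Z)-2-iodoprop-1-en-1-yl]furan-2(5H)-one, via selenoxide 13 (not isolated)
Conditions: H2O2 (30 % aq., 3 equiv), CH2Cl2, 0 °C → rt
Reagents that add atoms: none
Why: Oxidation to selenoxide 13 is followed by syn-elimination (selenoxide elimination), which goes toward the ring C7–H and not toward the carbinol carbon, giving the conjugated endocyclic butenolide without base.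

Step 10
Reactants: 14 (R)-3-(hydroxymethyl)-5-[(Z)-2-iodoprop-1-en-1-yl]furan-2(5H)-one
Product: 15 (R)-3-{[(tert-butyldimethylsilyl)oxy]methyl}-5-[(Z)-2-iodoprop-1-en-1-yl]furan-2(5H)-one
Conditions: TBSCl, imidazole, CH2Cl2, 0 °C
Reagents that add atoms: tert-butyl(chloro)dimethylsilane, CC(C)(C)[Si](C)(C)Cl
Why: Silylation of the primary allylic alcohol keeps it from trapping the acylpalladium intermediate of step 11 as an ester.

**Union, furanone and seco precursor**

Step 11
Reactants: 15 (R)-3-{[(tert-butyldimethylsilyl)oxy]methyl}-5-[(Z)-2-iodoprop-1-en-1-yl]furan-2(5H)-one and 4 (R)-5-[(tert-butyldiphenylsilyl)oxy]-3-methylpent-1-yn-3-ol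
Product: 16 (S)-3-{[(tert-butyldimethylsilyl)oxy]methyl}-5-[(1Z,6R)-8-[(tert-butyldiphenylsilyl)oxy]-6-hydroxy-2,6-dimethyl-3-oxooct-1-en-4-yn-1-yl]furan-2(5H)-one
Conditions: PdCl2(PPh3)2 (5 mol %), CuI (5 mol %), Et3N, THF, CO (1 atm), rt
Reagents that add atoms: carbon monoxide, [C-]#[O+]
Why: Carbonylative Sonogashira coupling: oxidative addition of the vinyl iodide to zerovalent palladium with retention of the Z geometry, CO insertion to the acylpalladium and transfer of the copper acetylide give the alkynyl ketone, with C3 coming from CO; the tertiary alcohol, lactone and silyl ethers are spectators.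

Step 12
Reactants: 16 (S)-3-{[(tert-butyldimethylsilyl)oxy]methyl}-5-[(1Z,6R)-8-[(tert-butyldiphenylsilyl)oxy]-6-hydroxy-2,6-dimethyl-3-oxooct-1-en-4-yn-1-yl]furan-2(5H)-one
Product: 18 (S)-3-{[(tert-butyldimethylsilyl)oxy]methyl}-5-{(Z)-2-[(R)-5-{2-[(tert-butyldiphenylsilyl)oxy]ethyl}-5-methyl-4-oxo-4,5-dihydrofuran-2-yl]prop-1-en-1-yl}furan-2(5H)-one, via hydroxy diketone 17 (not isolated)
Conditions: (p-CF3C6H4)3PAuCl (5 mol %), AgOSO2CF3 (5 mol %), H2O (2 equiv), toluene, rt
Reagents that add atoms: water, O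
Why: Gold-catalysed cycloisomerisation of a γ-hydroxy ynone to a 3(2H)-furanone: conjugate hydration of the alkyne at C1 gives diketone 17, whose C10 hydroxyl adds to the C3 carbonyl and loses water (cyclodehydration); the C10–O bond is never broken and the non-basic medium should keep the Z-alkene and C6.

Step 13
Reactants: 18 (S)-3-{[(tert-butyldimethylsilyl)oxy]methyl}-5-{(Z)-2-[(R)-5-{2-[(tert-butyldiphenylsilyl)oxy]ethyl}-5-methyl-4-oxo-4,5-dihydrofuran-2-yl]prop-1-en-1-yl}furan-2(5H)-one
Product: 19 (S)-3-(hydroxymethyl)-5-{(Z)-2-[(R)-5-(2-hydroxyethyl)-5-methyl-4-oxo-4,5-dihydrofuran-2-yl]prop-1-en-1-yl}furan-2(5H)-one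
Conditions: HF·pyridine, pyridine, THF, 0 °C → rt
Reagents that add atoms: none
Why: Fluoride-mediated desilylation removes both silyl ethers under mildly acidic conditions that the furanone, the butenolide and the acidic C6–H should tolerate.

Step 14
Reactants: 19 (S)-3-(hydroxymethyl)-5-{(Z)-2-[(R)-5-(2-hydroxyethyl)-5-methyl-4-oxo-4,5-dihydrofuran-2-yl]prop-1-en-1-yl}furan-2(5H)-one
Product: 21 (S)-3-(bromomethyl)-5-{(Z)-2-[(R)-5-(2-hydroxyethyl)-5-methyl-4-oxo-4,5-dihydrofuran-2-yl]prop-1-en-1-yl}furan-2(5H)-one, via alkoxysulfonium bromide 20 (not isolated)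
Conditions: NBS, Me2S, CH2Cl2, −20 → 0 °C; aq. work-up
Reagents that add atoms: N-bromosuccinimide, BrN1C(=O)CCC1=O
Why: Corey–Kim halogenation: both alcohols form alkoxysulfonium salts, but only the allylic one (20) is displaced by bromide at 0 °C, while the saturated C8 alkoxysulfonium returns the alcohol on aqueous work-up.

Step 15
Reactants: 21 (S)-3-(bromomethyl)-5-{(Z)-2-[(R)-5-(2-hydroxyethyl)-5-methyl-4-oxo-4,5-dihydrofuran-2-yl]prop-1-en-1-yl}furan-2(5H)-one
Product: 22 2-[(2R)-5-{(1Z)-1-[(2S)-4-(bromomethyl)-5-oxo-2,5-dihydrofuran-2-yl]prop-1-en-2-yl}-2-methyl-3-oxo-2,3-dihydrofuran-2-yl]acetaldehyde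
Conditions: Dess–Martin periodinane, CH2Cl2, 0 °C → rt
Reagents that add atoms: none
Why: Dess–Martin oxidation of the primary C8 alcohol under neutral conditions should give the β-oxygenated aldehyde without β-elimination and leave the allylic bromide intact.

Step 16
Reactants: 22 2-[(2R)-5-{(1Z)-1-[(2S)-4-(bromomethyl)-5-oxo-2,5-dihydrofuran-2-yl]prop-1-en-2-yl}-2-methyl-3-oxo-2,3-dihydrofuran-2-yl]acetaldehyde
Product: 24 (6S,7S,8R,10R)-3,10-epoxy-8-hydroxy-1-oxogermacra-2,4(Z),11(13)-trien-12,6-olide, via allylchromium dichloride 23 (not isolated)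
Conditions: CrCl2 (8 equiv), THF, rt, slow addition of 22 (final 0.002 M); aq. work-up
Reagents that add atoms: none
Why: Proposed new method: CrCl2 (two divalent chromium centres per C–Br bond) reduces the allylic bromide to allylchromium 23, whose γ-carbon C7 adds to the chromium-bound C8 aldehyde through a six-membered chair transition state, forming C7–C8 and shifting the alkene to exocyclic C11=C13; the closest known reactions are the intermolecular zinc, indium and CrCl2 Barbier additions of 3-(bromomethyl)butenolides to aldehydes and the CrCl2 or zinc ring closures of 2-(bromomethyl)acrylates onto aldehydes, which do form medium rings. The ten-membered carbocycle C1–C10 closes in the exo mode (10-exo-trig attack of C7 on the C8 carbonyl, the oxygen staying outside the ring), helped by three rigid turn elements, the planar butenolide, the Z-alkene C4=C5 and the furanone. C7 is controlled by the C6 stereocentre: bonding on the butenolide face anti to the C6 alkenyl group gives the trans-fused lactone (H6 and H7 trans), as in intermolecular additions of γ-substituted reagents. C8 is controlled by the chair: the ring holds C6 trans to C13, so the reagent is an E-type γ-substituted allylmetal and the aldehyde chain (C9) sits pseudo-equatorial, which leads to the anti (7S,8R) homoallylic alcohol, with the fixed C6 and C10 centres selecting the ring conformer. The step needs γ- over α-attack (α-attack through C13 would require a twelve-membered ring and is not the normal mode of allylchromium reagents), ring closure over oligomerisation (slow addition, high dilution) and chemoselectivity for bromide and aldehyde (the neutral aprotic medium should leave the dienone, the lactone and the β-oxygenated aldehyde alone).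

**Side-chain acid and final acylation**

Step 17
Reactants: 25 tert-butyl acrylate and 26 acetaldehyde
Product: 27 tert-butyl 3-hydroxy-2-methylidenebutanoate (racemic)
Conditions: DABCO, 1,4-dioxane/H2O, rt
Reagents that add atoms: none
Why: Morita–Baylis–Hillman reaction: DABCO adds to the acrylate, the ammonium enolate adds to acetaldehyde and elimination regenerates the catalyst; the product is racemic, which is irrelevant because its stereocentre is removed in step 19.

Step 18
Reactants: 27 tert-butyl 3-hydroxy-2-methylidenebutanoate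
Product: 28 tert-butyl 3-acetoxy-2-methylidenebutanoate (racemic)
Conditions: Ac2O, DMAP (cat.), pyridine, CH2Cl2, 0 °C → rt
Reagents that add atoms: acetic anhydride, CC(=O)OC(C)=O
Why: Nucleophile-catalysed acetylation of the secondary allylic alcohol.

Step 19
Reactants: 28 tert-butyl 3-acetoxy-2-methylidenebutanoate
Product: 29 tert-butyl (E)-2-(acetoxymethyl)but-2-enoate
Conditions: DABCO (20 mol %), THF, reflux
Reagents that add atoms: none
Why: Amine-catalysed 1,3-transposition of a Morita–Baylis–Hillman acetate (SN2′ addition of DABCO with loss of acetate, then return of acetate at the CH2 terminus) should give the thermodynamically preferred primary acetate with the trisubstituted E-alkene, methyl trans to the ester as in tiglates.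

Step 20
Reactants: 29 tert-butyl (E)-2-(acetoxymethyl)but-2-enoate
Product: 30 (E)-2-(acetoxymethyl)but-2-enoic acid
Conditions: CF3CO2H, CH2Cl2, 0 °C → rt
Reagents that add atoms: none
Why: Acidolysis of the tert-butyl ester (loss of 2-methylpropene through the tert-butyl cation) frees the acid while the primary acetate, which would not survive saponification, is untouched.

Step 21
Reactants: 24 (6S,7S,8R,10R)-3,10-epoxy-8-hydroxy-1-oxogermacra-2,4(Z),11(13)-trien-12,6-olide and 30 (E)-2-(acetoxymethyl)but-2-enoic acid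
Product: 32 (6S,7S,8R,10R)-8-[(E)-2-(acetoxymethyl)but-2-enoyloxy]-3,10-epoxy-1-oxogermacra-2,4(Z),11(13)-trien-12,6-olide (CNP0176571.1), via mixed anhydride 31 (not isolated)
Conditions: 2,4,6-Cl3C6H2COCl, Et3N, toluene, rt; then 24, DMAP, rt
Reagents that add atoms: none
Why: Yamaguchi esterification: mixed anhydride 31 transfers the enoyl group via its acylpyridinium to the hindered secondary C8 hydroxyl, an O-acylation that keeps the C8 configuration.

**Compound list**

1 | (E)-3-methylpent-2-en-4-yn-1-ol | C#C/C(C)=C/CO | starting material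
2 | [(2S,3S)-3-ethynyl-3-methyloxiran-2-yl]methanol | OC[C@@H]1O[C@@]1(C)C#C | intermediate
3 | (R)-3-methylpent-4-yne-1,3-diol | C#C[C@@](C)(CCO)O | intermediate
4 | (R)-5-[(tert-butyldiphenylsilyl)oxy]-3-methylpent-1-yn-3-ol | C#C[C@@](C)(CCO[Si](c1ccccc1)(c1ccccc1)C(C)(C)C)O | intermediate
5 | (R)-5-oxotetrahydrofuran-2-carboxylic acid | OC(=O)[C@H]1CCC(=O)O1 | starting material
6 | (R)-5-(hydroxymethyl)dihydrofuran-2(3H)-one | OC[C@H]1CCC(=O)O1 | intermediate
7 | (R)-5-oxotetrahydrofuran-2-carbaldehyde | O=C[C@H]1CCC(=O)O1 | intermediate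
8 | (R)-5-[(Z)-2-iodoprop-1-en-1-yl]dihydrofuran-2(3H)-one | I/C(C)=C\[C@H]1CCC(=O)O1 | intermediate
9 | lithium enolate of 8 | I/C(C)=C\[C@H]1CC=C(O[Li])O1 | intermediate (not isolated)
10 | (5R)-5-[(Z)-2-iodoprop-1-en-1-yl]-3-(phenylselanyl)dihydrofuran-2(3H)-one, C3 epimers | I/C(C)=C\[C@H]1CC([Se]c2ccccc2)C(=O)O1 | intermediate
11 | lithium enolate of 10 | I/C(C)=C\[C@H]1CC([Se]c2ccccc2)=C(O[Li])O1 | intermediate (not isolated)
12 | (5R)-3-(hydroxymethyl)-5-[(Z)-2-iodoprop-1-en-1-yl]-3-(phenylselanyl)dihydrofuran-2(3H)-one, C3 epimers | I/C(C)=C\[C@H]1CC(CO)([Se]c2ccccc2)C(=O)O1 | intermediate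
13 | selenoxide of 12 | I/C(C)=C\[C@H]1CC(CO)([Se](=O)c2ccccc2)C(=O)O1 | intermediate (not isolated)
14 | (R)-3-(hydroxymethyl)-5-[(Z)-2-iodoprop-1-en-1-yl]furan-2(5H)-one | I/C(C)=C\[C@H]1C=C(CO)C(=O)O1 | intermediate
15 | (R)-3-{[(tert-butyldimethylsilyl)oxy]methyl}-5-[(Z)-2-iodoprop-1-en-1-yl]furan-2(5H)-one | I/C(C)=C\[C@H]1C=C(CO[Si](C)(C)C(C)(C)C)C(=O)O1 | intermediate
16 | (S)-3-{[(tert-butyldimethylsilyl)oxy]methyl}-5-[(1Z,6R)-8-[(tert-butyldiphenylsilyl)oxy]-6-hydroxy-2,6-dimethyl-3-oxooct-1-en-4-yn-1-yl]furan-2(5H)-one | CC(C)(C)[Si](c1ccccc1)(c1ccccc1)OCC[C@@](C)(O)C#CC(=O)/C(C)=C\[C@H]1C=C(CO[Si](C)(C)C(C)(C)C)C(=O)O1 | intermediate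
17 | hydroxy 1,3-diketone from hydration of 16 at C1 | CC(C)(C)[Si](c1ccccc1)(c1ccccc1)OCC[C@@](C)(O)C(=O)CC(=O)/C(C)=C\[C@H]1C=C(CO[Si](C)(C)C(C)(C)C)C(=O)O1 | intermediate (not isolated)
18 | (S)-3-{[(tert-butyldimethylsilyl)oxy]methyl}-5-{(Z)-2-[(R)-5-{2-[(tert-butyldiphenylsilyl)oxy]ethyl}-5-methyl-4-oxo-4,5-dihydrofuran-2-yl]prop-1-en-1-yl}furan-2(5H)-one | CC(C)(C)[Si](C)(C)OCC1=C[C@@H](OC1=O)/C=C(/C)C2=CC(=O)[C@@](C)(CCO[Si](c3ccccc3)(c3ccccc3)C(C)(C)C)O2 | intermediate
19 | (S)-3-(hydroxymethyl)-5-{(Z)-2-[(R)-5-(2-hydroxyethyl)-5-methyl-4-oxo-4,5-dihydrofuran-2-yl]prop-1-en-1-yl}furan-2(5H)-one | OCC1=C[C@@H](OC1=O)/C=C(/C)C2=CC(=O)[C@@](C)(CCO)O2 | intermediate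
20 | C13 alkoxydimethylsulfonium bromide of 19 | C[S+](C)OCC1=C[C@@H](OC1=O)/C=C(/C)C2=CC(=O)[C@@](C)(CCO)O2.[Br-] | intermediate (not isolated)
21 | (S)-3-(bromomethyl)-5-{(Z)-2-[(R)-5-(2-hydroxyethyl)-5-methyl-4-oxo-4,5-dihydrofuran-2-yl]prop-1-en-1-yl}furan-2(5H)-one | BrCC1=C[C@@H](OC1=O)/C=C(/C)C2=CC(=O)[C@@](C)(CCO)O2 | intermediate
22 | 2-[(2R)-5-{(1Z)-1-[(2S)-4-(bromomethyl)-5-oxo-2,5-dihydrofuran-2-yl]prop-1-en-2-yl}-2-methyl-3-oxo-2,3-dihydrofuran-2-yl]acetaldehyde (seco-C7,C8 precursor) | BrCC1=C[C@@H](OC1=O)/C=C(/C)C2=CC(=O)[C@@](C)(CC=O)O2 | intermediate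
23 | allylchromium dichloride from 22 (trivalent chromium on C13) | Cl[Cr](Cl)CC1=C[C@@H](OC1=O)/C=C(/C)C2=CC(=O)[C@@](C)(CC=O)O2 | intermediate (not isolated)
24 | (6S,7S,8R,10R)-3,10-epoxy-8-hydroxy-1-oxogermacra-2,4(Z),11(13)-trien-12,6-olide (core alcohol) | C=C1C(=O)O[C@H]2/C=C(/C)C3=CC(=O)[C@@](C)(C[C@@H](O)[C@H]12)O3 | intermediate
25 | tert-butyl acrylate | C=CC(=O)OC(C)(C)C | starting material
26 | acetaldehyde | CC=O | starting material
27 | tert-butyl 3-hydroxy-2-methylidenebutanoate (racemic) | C=C(C(C)O)C(=O)OC(C)(C)C | intermediate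
28 | tert-butyl 3-acetoxy-2-methylidenebutanoate (racemic) | C=C(C(C)OC(C)=O)C(=O)OC(C)(C)C | intermediate
29 | tert-butyl (E)-2-(acetoxymethyl)but-2-enoate | CC(=O)OC/C(=C\C)C(=O)OC(C)(C)C | intermediate
30 | (E)-2-(acetoxymethyl)but-2-enoic acid | CC(=O)OC/C(=C\C)C(=O)O | intermediate
31 | (E)-2-(acetoxymethyl)but-2-enoic 2,4,6-trichlorobenzoic anhydride | CC(=O)OC/C(=C\C)C(=O)OC(=O)c1c(Cl)cc(Cl)cc1Cl | intermediate (not isolated)
32 | (6S,7S,8R,10R)-8-[(E)-2-(acetoxymethyl)but-2-enoyloxy]-3,10-epoxy-1-oxogermacra-2,4(Z),11(13)-trien-12,6-olide (CNP0176571.1) | C=C1C(=O)O[C@H]2/C=C(/C)C3=CC(=O)[C@@](C)(C[C@@H](OC(=O)/C(=C/C)COC(C)=O)[C@H]12)O3 | target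

**Step count**

Total: 21 steps. Longest linear sequence: 14 steps (5 → 32 through steps 4–16 and 21).

**Three steps most likely to fail**

1. Step 16 (proposed new method). Oligomerisation or simple reduction of the allylchromium may outrun the strained ten-membered closure, or closure may take the wrong aldehyde face. The fallback reverses the order of bond formation with known reactions, forming C7–C8 between two small pieces and closing the ring at C3. It sets out from 14 and 3 and comes back to the route at target 32. Corey–Kim bromination of 14 (NBS, Me2S) would give (R)-3-(bromomethyl)-5-[(Z)-2-iodoprop-1-en-1-yl]furan-2(5H)-one F1. Selective oxidation of the primary alcohol of 3 (TEMPO, PhI(OAc)2) would give (R)-3-hydroxy-3-methylpent-4-ynal F2. Zinc-mediated Barbier addition of F1 to F2 (Zn, THF/aq. NH4Cl), the known intermolecular reaction of this reagent class, should give (4S,5R)-4-[(1R,3R)-1,3-dihydroxy-3-methylpent-4-yn-1-yl]-5-[(Z)-2-iodoprop-1-en-1-yl]-3-methylidenedihydrofuran-2(3H)-one F3. Yamaguchi acylation of its secondary hydroxyl with acid 30 would give (1R,3R)-3-hydroxy-1-{(2R,3S)-2-[(Z)-2-iodoprop-1-en-1-yl]-4-methylidene-5-oxotetrahydrofuran-3-yl}-3-methylpent-4-yn-1-yl (E)-2-(acetoxymethyl)but-2-enoate F4. Intramolecular carbonylative Sonogashira coupling at high dilution (PdCl2(PPh3)2, CuI, Et3N, CO) would close the carbocycle to (6S,7S,8R,10R)-8-[(E)-2-(acetoxymethyl)but-2-enoyloxy]-10-hydroxy-3-oxogermacra-4(Z),11(13)-dien-1-yn-12,6-olide F5. Gold-catalysed hydrative cyclisation as in step 12, now transannular, would give 32.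

2. Step 11. Direct alkynylation of the vinylpalladium before CO insertion would give an enyne lacking C3, and the amine base may epimerise C6 of the butenolide. The fallback forms C3–C4 by a chromium-mediated carbonyl addition instead of a carbonylation. It sets out from 4 and 15 and comes back at 16. Double deprotonation of 4 (n-BuLi) and formylation with DMF would give (R)-6-[(tert-butyldiphenylsilyl)oxy]-4-hydroxy-4-methylhex-2-ynal F6. Nozaki–Hiyama–Kishi coupling of vinyl iodide 15 with F6 (CrCl2, NiCl2 cat., DMF), which keeps the Z geometry and uses no amine, would give (5S)-3-{[(tert-butyldimethylsilyl)oxy]methyl}-5-[(1Z,6R)-8-[(tert-butyldiphenylsilyl)oxy]-3,6-dihydroxy-2,6-dimethyloct-1-en-4-yn-1-yl]furan-2(5H)-one F7 as a mixture at the new carbinol. Oxidation of that allylic, propargylic alcohol with MnO2 would give 16.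

3. Step 12. A silyl ether or lactone oxygen may capture the gold-activated alkyne, or the Z-enone may isomerise, instead of conjugate hydration at C1. The fallback replaces π-acid catalysis by nucleophilic amination. It sets out from 16 and comes back at 18. Conjugate addition of Et2NH (EtOH, 0 °C) to the ynone would give the isolable enaminone (5S)-3-{[(tert-butyldimethylsilyl)oxy]methyl}-5-[(1Z,4E,6R)-8-[(tert-butyldiphenylsilyl)oxy]-5-(diethylamino)-6-hydroxy-2,6-dimethyl-3-oxoocta-1,4-dien-1-yl]furan-2(5H)-one F8. Hydrolysis and cyclodehydration in AcOH/H2O/THF would give 18.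

**Further compounds**

F1 | step 16 | (R)-3-(bromomethyl)-5-[(Z)-2-iodoprop-1-en-1-yl]furan-2(5H)-one | I/C(C)=C\[C@H]1C=C(CBr)C(=O)O1
F2 | step 16 | (R)-3-hydroxy-3-methylpent-4-ynal | C#C[C@@](C)(CC=O)O
F3 | step 16 | (4S,5R)-4-[(1R,3R)-1,3-dihydroxy-3-methylpent-4-yn-1-yl]-5-[(Z)-2-iodoprop-1-en-1-yl]-3-methylidenedihydrofuran-2(3H)-one | C=C1C(=O)O[C@@H](/C=C(/C)I)[C@@H]1[C@H](O)C[C@@](C)(O)C#C
F4 | step 16 | (1R,3R)-3-hydroxy-1-{(2R,3S)-2-[(Z)-2-iodoprop-1-en-1-yl]-4-methylidene-5-oxotetrahydrofuran-3-yl}-3-methylpent-4-yn-1-yl (E)-2-(acetoxymethyl)but-2-enoate | C=C1C(=O)O[C@@H](/C=C(/C)I)[C@@H]1[C@H](OC(=O)/C(=C/C)COC(C)=O)C[C@@](C)(O)C#C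
F5 | step 16 | (6S,7S,8R,10R)-8-[(E)-2-(acetoxymethyl)but-2-enoyloxy]-10-hydroxy-3-oxogermacra-4(Z),11(13)-dien-1-yn-12,6-olide | C=C1C(=O)O[C@H]2/C=C(/C)C(=O)C#C[C@](C)(O)C[C@@H](OC(=O)/C(=C/C)COC(C)=O)[C@H]12
F6 | step 11 | (R)-6-[(tert-butyldiphenylsilyl)oxy]-4-hydroxy-4-methylhex-2-ynal | O=CC#C[C@@](C)(CCO[Si](c1ccccc1)(c1ccccc1)C(C)(C)C)O
F7 | step 11 | (5S)-3-{[(tert-butyldimethylsilyl)oxy]methyl}-5-[(1Z,6R)-8-[(tert-butyldiphenylsilyl)oxy]-3,6-dihydroxy-2,6-dimethyloct-1-en-4-yn-1-yl]furan-2(5H)-one, mixture at the C3 carbinol of the chain | CC(C)(C)[Si](c1ccccc1)(c1ccccc1)OCC[C@@](C)(O)C#CC(O)/C(C)=C\[C@H]1C=C(CO[Si](C)(C)C(C)(C)C)C(=O)O1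
F8 | step 12 | (5S)-3-{[(tert-butyldimethylsilyl)oxy]methyl}-5-[(1Z,4E,6R)-8-[(tert-butyldiphenylsilyl)oxy]-5-(diethylamino)-6-hydroxy-2,6-dimethyl-3-oxoocta-1,4-dien-1-yl]furan-2(5H)-one | CCN(CC)/C(=C/C(=O)/C(C)=C\[C@H]1C=C(CO[Si](C)(C)C(C)(C)C)C(=O)O1)[C@](C)(O)CCO[Si](c1ccccc1)(c1ccccc1)C(C)(C)C
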